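The readings are calculated from invented constants, noise included.

In this closed, stirred vessel the tautomer is an intermediate: substrate makes it reversibly, reagent carries it on to target, and substrate and reagent also form the isomer of the product. Its amount therefore rises and falls, and we want the top of that curve.

all flasks: substrate 0.050 M
- north-east: reagent 1.7 equiv; run made earlier
- south-west: reagent 2.6 equiv; run made earlier
- flask: reagent 1.20 equiv; time 15 d

- north-east (time / d: tautomer / %, target / %): 0.417: 10, 1; 1.25: 12, 4; 5.00: 8, 11; 20.0: 6, 13
- south-west (time / d: tautomer / %, target / %): 0.417: 10, 2; 1.25: 11, 7; 5.00: 7, 13; 20.0: 4, 14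

(standard deviation of a reading: 1.5 percentage points)

- the analysis behind the earlier runs scatters by 1.5 percentage points, standard deviation
- reactions considered so far: substrate <-> tautomer; substrate + reagent -> isomer of the product; reagent + tautomer -> target; 2 reagent -> homo dimer

- the best time, 15 d at the latest, for tautomer
- the amount of tautomer, in percent of the substrate charged, at that time

The highest tautomer reading stands at 1.25 d in both runs: 12% with 1.7 equiv of reagent and 11% with 2.6 equiv. I replace the unknown curve of peak against reagent by a straight line through these two points. Its slope is the peak cost of reagent, the tautomer lost at the top for each equivalent added: 1.1 percentage points per equivalent. Going down to 1.20 equiv, I reckon a peak of 12.6%. This is a weak slope, a gap of 1 point against a scatter of 1.5 points, and it says nothing about the time.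

The forecast gives 12.8% at 1.4 d, adding that “The maximum is broad, so its time is less certain than its height”.

The flask gives 12.6% at 1.57 d, and my line gave 12.6%.

    substrate ⇌ tautomer (K = 0.260, k = 0.0148 h⁻¹)
    substrate + reagent → isomer of the product (k = 0.304 L mol⁻¹ h⁻¹)
    reagent + tautomer → target (k = 0.538 L mol⁻¹ h⁻¹)
    2 reagent → homo dimer (k = 0.344 L mol⁻¹ h⁻¹)

I carry the peak cost to the neighbouring flask with 4.80 equiv of reagent, all else held. From the south-west run, the peak cost puts its peak at 8.56%, which is 4.2 points below the forecast's 12.8% for the flask with 1.20 equiv. That neighbouring flask gives 7.64%, which is 0.92 points below the line.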